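**Retrosynthetic overview** (ring numbering: O1, C2(=O), C3, C4(OH), C5H2, C6H(CH3))
- The last C–C bond is C3–C1' of the acyl group: carbodiimide O-acylation of pyranone 9 with side-chain acid 20 and O-to-C acyl shift, then removal of the tert-butyl ester and the silyl ether.
- Acid 20: the skipped diene comes from a ruthenium-catalysed alkene–alkyne coupling of allyl ester 17 with methyl pent-4-ynoate; the stereotriad comes from (S)-2-methylbutanoic acid by Noyori hydrogenation (carbinol) and Fráter–Seebach allylation (C2).
- Ring 9: the segment C4(=O)–C5H2–C6H(CH3)–O1 of the dihydropyran-2,4-dione is a β-oxygenated ketone, the retron of a 4,5-dihydroisoxazole. C4–C5 and O1–C6 are therefore made together by a tartrate/zinc-controlled [3+2] cycloaddition of the nitrile oxide C4≡N–O1 (carrying C3 and the C2 ester) to allyl alcohol, whose CH2OH later becomes the C6 methyl.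
- Ring order: the temporary isoxazoline first (step 3); one reductive operation then unmasks the aldol and lactonisation closes the dihydropyranone (step 5); no other ring is formed.

Key step: step 3

Remark: the target is written as the C4-enol tautomer of a 3-acyl-dihydropyran-2,4-dione; the tautomers equilibrate, so the route aims at the tricarbonyl compound as such.

Step 1
Reactants: 1 methyl 3,3-dimethoxypropanoate
Product: 2 methyl 3-(hydroxyimino)propanoate
Conditions: NH2OH·HCl, H2O/MeOH, 25 °C
Reagents that add atoms: hydroxylamine hydrochloride, Cl.NO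
Why: Acid-promoted acetal hydrolysis with oxime condensation in the same flask (oximation), in which the hydrochloride supplies the acid and the mildly acidic medium together with the mainly (E)-configured aldoxime should keep the oxime oxygen from closing onto the ester.

Step 2
Reactants: 2 methyl 3-(hydroxyimino)propanoate
Product: 3 methyl (3Z)-3-chloro-3-(hydroxyimino)propanoate
Conditions: NCS, DMF, 25 °C
Reagents that add atoms: N-chlorosuccinimide, O=C1CCC(=O)N1Cl
Why: Electrophilic chlorination of an aldoxime with NCS (hydroximoyl chloride formation) is the standard entry to nitrile oxide precursors and should leave the ester and the activated methylene untouched at this temperature.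

Step 3
Reactants: 3 methyl (3Z)-3-chloro-3-(hydroxyimino)propanoate; 4 prop-2-en-1-ol (allyl alcohol)
Product: 6 methyl 2-[(5S)-5-(hydroxymethyl)-4,5-dihydro-1,2-oxazol-3-yl]acetate, via nitrile oxide 5 (not isolated)
Conditions: 4, Et2Zn (1 equiv), (S,S)-diisopropyl tartrate (1 equiv), CHCl3, 0 °C; then Et2Zn (1 equiv); then 3 (slow addition), 0 °C; aq. NH4Cl
Reagents that add atoms: none
Why: Et2Zn converts allyl alcohol and the tartrate into a zinc alkoxide–tartrate complex and dehydrochlorinates 3 to the zinc-bound nitrile oxide 5, which adds across the alkene in a concerted, suprafacial [3+2] cycloaddition that forms C4–C5 and O1–C6 (target numbering) in one transition state. The closest known reaction type is the tartrate/zinc-mediated asymmetric 1,3-dipolar cycloaddition of nitrile oxides to allylic alcohols, shown for aryl and alkyl nitrile oxides. The only ring closed is the temporary 4,5-dihydroisoxazole, formed by cycloaddition and not by a polar ring closure, and its N–O bond is the latent C4 carbonyl and C6 hydroxyl. The new stereocentre (C5 of the isoxazoline, C6 of the target) is controlled by the tartrate, which bridges the two zinc atoms and presents one enantiotopic face of the alkene to the dipole; the (S,S)-ester is expected, by analogy with the established sense of this reaction, to give (5S), and the antipodal ester is taken if the first run shows the opposite sense. The step needs regioselectivity (oxygen to the substituted alkene carbon), which the steric and orbital preference of monosubstituted alkenes secures and the zinc alkoxide tether reinforces, and enantioselectivity, which the tartrate secures. It also needs the dipole to add faster than it dimerises to the furoxan or is attacked at its ester, which slow addition of 3 at 0 °C should secure because 5 is then formed only at zinc next to the dipolarophile.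

Step 4
Reactants: 6 methyl 2-[(5S)-5-(hydroxymethyl)-4,5-dihydro-1,2-oxazol-3-yl]acetate
Product: 7 methyl 2-[(5S)-5-[(phenylsulfanyl)methyl]-4,5-dihydro-1,2-oxazol-3-yl]acetate
Conditions: PhSSPh, Bu3P, pyridine, 25 °C
Reagents that add atoms: diphenyl disulfide, c1ccc(cc1)SSc1ccccc1
Why: Hata-type redox condensation (Bu3P/PhSSPh) converts the primary alcohol into the phenyl sulfide through an alkoxyphosphonium ion by SN2 at a CH2 group, so the C5 stereocentre is not touched and the isoxazoline and the ester should survive the neutral conditions.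

Step 5
Reactants: 7 methyl 2-[(5S)-5-[(phenylsulfanyl)methyl]-4,5-dihydro-1,2-oxazol-3-yl]acetate
Product: 9 (6R)-4-hydroxy-6-methyl-5,6-dihydro-2H-pyran-2-one, via hydroxy keto ester 8 (not isolated)
Conditions: Raney Ni (W-2, excess), H2 (1 atm), B(OH)3, MeOH/H2O 5:1, 25 °C; filter; then 0.5 M NaOH, THF/H2O, 0 → 25 °C; then 1 M HCl to pH 2
Reagents that add atoms: water, O
Why: Raney Ni hydrogenolysis cleaves both the C–S bond (desulfurisation, CH2SPh to CH3) and the N–O bond of the isoxazoline, the boric acid buffer hydrolyses the resulting β-hydroxy imine to the ketone without retro-aldol cleavage, and base-mediated lactonisation of the δ-hydroxy β-keto ester followed by acidification closes the six-membered ring by acyl substitution at C2 (6-exo-trig), with the C6 stereocentre carried through unchanged.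

Step 6
Reactants: 10 (2S)-2-methylbutanoic acid; 11 2,2-dimethyl-1,3-dioxane-4,6-dione (Meldrum's acid)
Product: 13 tert-butyl (4S)-4-methyl-3-oxohexanoate, via acyl Meldrum's acid 12 (not isolated)
Conditions: DCC, DMAP, CH2Cl2, 0 → 25 °C; filter, wash with aq. KHSO4; then t-BuOH, toluene, 85 °C
Reagents that add atoms: tert-butanol, CC(C)(C)O
Why: Acylation of Meldrum's acid and thermolysis in tert-butanol (Oikawa–Yonemitsu β-keto ester synthesis) extend the acid by two carbons under near-neutral conditions, under which the α-stereocentre of the 2-methylbutanoyl unit should not epimerise.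

Step 7
Reactants: 13 tert-butyl (4S)-4-methyl-3-oxohexanoate
Product: 14 tert-butyl (3S,4S)-3-hydroxy-4-methylhexanoate
Conditions: H2 (50 atm), RuCl2[(R)-BINAP] (0.5 mol %), MeOH, 50 °C
Reagents that add atoms: none
Why: Noyori asymmetric hydrogenation of a β-keto ester, in which the ester-chelated ruthenium–(R)-BINAP catalyst delivers hydride to one carbonyl face under catalyst control (the small methyl/ethyl difference at C4 exerts little bias) and should give the (3S) carbinol, the same spatial sense as in the reduction of simple acetoacetates.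

Step 8
Reactants: 14 tert-butyl (3S,4S)-3-hydroxy-4-methylhexanoate; 15 3-bromoprop-1-ene (allyl bromide)
Product: 16 tert-butyl (2R,3R,4S)-3-hydroxy-4-methyl-2-(prop-2-en-1-yl)hexanoate
Conditions: LiN(iPr)2 (2.2 equiv), THF, −78 → −20 °C; then 15, DMPU, −78 → −10 °C
Reagents that add atoms: none
Why: Fráter–Seebach alkylation, in which the chelated lithium alkoxide–enolate dianion is allylated on the face opposite the C3 substituent, which sets C2 with 2,3-anti relative configuration, that is (2R).

Step 9
Reactants: 16 tert-butyl (2R,3R,4S)-3-hydroxy-4-methyl-2-(prop-2-en-1-yl)hexanoate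
Product: 17 tert-butyl (2R,3R,4S)-4-methyl-2-(prop-2-en-1-yl)-3-[(triethylsilyl)oxy]hexanoate
Conditions: TESOTf, 2,6-lutidine, CH2Cl2, −78 → 0 °C
Reagents that add atoms: triethylsilyl trifluoromethanesulfonate, CC[Si](CC)(CC)OS(=O)(=O)C(F)(F)F
Why: Silylation of the hindered secondary alcohol with a silyl triflate and a hindered pyridine base (silyl ether protection) blocks the hydroxyl for the later carbodiimide coupling and is mild enough for the tert-butyl ester.

Step 10
Reactants: 17 tert-butyl (2R,3R,4S)-4-methyl-2-(prop-2-en-1-yl)-3-[(triethylsilyl)oxy]hexanoate; 18 methyl pent-4-ynoate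
Product: 19 1-tert-butyl 9-methyl (2R,3E)-6-methylidene-2-[(1R,2S)-2-methyl-1-[(triethylsilyl)oxy]butyl]non-3-enedioate
Conditions: [CpRu(MeCN)3]PF6 (10 mol %), acetone, 25 °C
Reagents that add atoms: none
Why: Ruthenium-catalysed alkene–alkyne coupling (Trost Alder-ene type), in which a ruthenacyclopentene forms from the alkyne and the monosubstituted alkene and β-hydride elimination of the allylic hydrogen followed by reductive elimination should give the 1,4-diene with the 1,1-disubstituted alkene from the terminal alkyne and an (E)-1,2-disubstituted alkene, without touching the C2 stereocentre, the esters or the silyl ether.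

Step 11
Reactants: 19 1-tert-butyl 9-methyl (2R,3E)-6-methylidene-2-[(1R,2S)-2-methyl-1-[(triethylsilyl)oxy]butyl]non-3-enedioate
Product: 20 (6E,8R,9R,10S)-8-(tert-butoxycarbonyl)-10-methyl-4-methylidene-9-[(triethylsilyl)oxy]dodec-6-enoic acid
Conditions: Me3SnOH, ClCH2CH2Cl, 70 °C; then wash with 0.1 M HCl
Reagents that add atoms: trimethyltin hydroxide, C[Sn](C)(C)O
Why: Chemoselective ester hydrolysis with Me3SnOH, in which the neutral tin hydroxide cleaves the unhindered methyl ester but not the hindered tert-butyl ester and should neither epimerise C8 nor move the β,γ-double bond into conjugation.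

Step 12
Reactants: 20 (6E,8R,9R,10S)-8-(tert-butoxycarbonyl)-10-methyl-4-methylidene-9-[(triethylsilyl)oxy]dodec-6-enoic acid; 9 (6R)-4-hydroxy-6-methyl-5,6-dihydro-2H-pyran-2-one
Product: 22 tert-butyl (2R,3E)-9-[(6R)-4-hydroxy-6-methyl-2-oxo-5,6-dihydro-2H-pyran-3-yl]-6-methylidene-2-[(1R,2S)-2-methyl-1-[(triethylsilyl)oxy]butyl]-9-oxonon-3-enoate, via enol ester 21 (not isolated)
Conditions: DCC (1.2 equiv), DMAP (1.3 equiv), CH2Cl2, 0 → 25 °C
Reagents that add atoms: none
Why: Steglich-type O-acylation of the acidic enol of 9 followed by DMAP-mediated 1,3-acyl shift (Fries-type O-to-C acyl migration) should give the thermodynamically favoured, hydrogen-bonded 3-acyl-4-hydroxy-dihydropyranone, a known way to acylate cyclic 1,3-dicarbonyl compounds at carbon.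

Step 13
Reactants: 22 tert-butyl (2R,3E)-9-[(6R)-4-hydroxy-6-methyl-2-oxo-5,6-dihydro-2H-pyran-3-yl]-6-methylidene-2-[(1R,2S)-2-methyl-1-[(triethylsilyl)oxy]butyl]-9-oxonon-3-enoate
Product: 24 (2R,3E)-9-[(6R)-4-hydroxy-6-methyl-2-oxo-5,6-dihydro-2H-pyran-3-yl]-2-[(1R,2S)-1-hydroxy-2-methylbutyl]-6-methylidene-9-oxonon-3-enoic acid, via silylated acid 23 (not isolated)
Conditions: TMSOTf, 2,6-lutidine, CH2Cl2, 0 °C; then 1 M HCl, THF/H2O, 25 °C
Reagents that add atoms: none
Why: Silyl triflate-mediated tert-butyl ester cleavage (loss of 2-methylpropene from the O-silylated ester in the presence of base, so that no strong protic acid meets the 1,1-disubstituted alkene) followed by mild aqueous acid hydrolysis of the trimethylsilyl ester, the silyl enol ether and the triethylsilyl ether should free the acid and the alcohol without epimerising C2 or opening the lactone.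

**Compound list**
1 | methyl 3,3-dimethoxypropanoate | COC(=O)CC(OC)OC | starting material
2 | methyl 3-(hydroxyimino)propanoate | COC(=O)CC=NO | intermediate
3 | methyl (3Z)-3-chloro-3-(hydroxyimino)propanoate | COC(=O)C/C(Cl)=N/O | intermediate
4 | prop-2-en-1-ol (allyl alcohol) | C=CCO | starting material
5 | 2-(methoxycarbonyl)acetonitrile oxide (nitrile oxide) | COC(=O)CC#[N+][O-] | intermediate
6 | methyl 2-[(5S)-5-(hydroxymethyl)-4,5-dihydro-1,2-oxazol-3-yl]acetate | C1[C@@H](CO)ON=C1CC(=O)OC | intermediate
7 | methyl 2-[(5S)-5-[(phenylsulfanyl)methyl]-4,5-dihydro-1,2-oxazol-3-yl]acetate | C1[C@@H](CSc2ccccc2)ON=C1CC(=O)OC | intermediate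
8 | methyl (5R)-5-hydroxy-3-oxohexanoate | COC(=O)CC(=O)C[C@@H](C)O | intermediate
9 | (6R)-4-hydroxy-6-methyl-5,6-dihydro-2H-pyran-2-one | O=C1C=C(O)C[C@@H](C)O1 | intermediate
10 | (2S)-2-methylbutanoic acid | OC(=O)[C@@H](C)CC | starting material
11 | 2,2-dimethyl-1,3-dioxane-4,6-dione (Meldrum's acid) | CC1(C)OC(=O)CC(=O)O1 | starting material
12 | 5-[(2S)-1-hydroxy-2-methylbutylidene]-2,2-dimethyl-1,3-dioxane-4,6-dione | CC1(C)OC(=O)C(=C(O)[C@@H](C)CC)C(=O)O1 | intermediate
13 | tert-butyl (4S)-4-methyl-3-oxohexanoate | CC(C)(C)OC(=O)CC(=O)[C@@H](C)CC | intermediate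
14 | tert-butyl (3S,4S)-3-hydroxy-4-methylhexanoate | CC(C)(C)OC(=O)C[C@H](O)[C@@H](C)CC | intermediate
15 | 3-bromoprop-1-ene (allyl bromide) | C=CCBr | starting material
16 | tert-butyl (2R,3R,4S)-3-hydroxy-4-methyl-2-(prop-2-en-1-yl)hexanoate | C=CC[C@@H](C(=O)OC(C)(C)C)[C@H](O)[C@@H](C)CC | intermediate
17 | tert-butyl (2R,3R,4S)-4-methyl-2-(prop-2-en-1-yl)-3-[(triethylsilyl)oxy]hexanoate | C=CC[C@@H](C(=O)OC(C)(C)C)[C@H](O[Si](CC)(CC)CC)[C@@H](C)CC | intermediate
18 | methyl pent-4-ynoate | C#CCCC(=O)OC | starting material
19 | 1-tert-butyl 9-methyl (2R,3E)-6-methylidene-2-[(1R,2S)-2-methyl-1-[(triethylsilyl)oxy]butyl]non-3-enedioate | C=C(C/C=C/[C@@H](C(=O)OC(C)(C)C)[C@H](O[Si](CC)(CC)CC)[C@@H](C)CC)CCC(=O)OC | intermediate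
20 | (6E,8R,9R,10S)-8-(tert-butoxycarbonyl)-10-methyl-4-methylidene-9-[(triethylsilyl)oxy]dodec-6-enoic acid | C=C(C/C=C/[C@@H](C(=O)OC(C)(C)C)[C@H](O[Si](CC)(CC)CC)[C@@H](C)CC)CCC(=O)O | intermediate
21 | (6R)-6-methyl-2-oxo-5,6-dihydro-2H-pyran-4-yl (6E,8R,9R,10S)-8-(tert-butoxycarbonyl)-10-methyl-4-methylidene-9-[(triethylsilyl)oxy]dodec-6-enoate | C=C(C/C=C/[C@@H](C(=O)OC(C)(C)C)[C@H](O[Si](CC)(CC)CC)[C@@H](C)CC)CCC(=O)OC1=CC(=O)O[C@H](C)C1 | intermediate
22 | tert-butyl (2R,3E)-9-[(6R)-4-hydroxy-6-methyl-2-oxo-5,6-dihydro-2H-pyran-3-yl]-6-methylidene-2-[(1R,2S)-2-methyl-1-[(triethylsilyl)oxy]butyl]-9-oxonon-3-enoate | C=C(C/C=C/[C@@H](C(=O)OC(C)(C)C)[C@H](O[Si](CC)(CC)CC)[C@@H](C)CC)CCC(=O)C1=C(O)C[C@@H](C)OC1=O | intermediate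
23 | trimethylsilyl (2R,3E)-6-methylidene-2-[(1R,2S)-2-methyl-1-[(triethylsilyl)oxy]butyl]-9-[(6R)-6-methyl-2-oxo-4-[(trimethylsilyl)oxy]-5,6-dihydro-2H-pyran-3-yl]-9-oxonon-3-enoate | C=C(C/C=C/[C@@H](C(=O)O[Si](C)(C)C)[C@H](O[Si](CC)(CC)CC)[C@@H](C)CC)CCC(=O)C1=C(O[Si](C)(C)C)C[C@@H](C)OC1=O | intermediate
24 | (2R,3E)-9-[(6R)-4-hydroxy-6-methyl-2-oxo-5,6-dihydro-2H-pyran-3-yl]-2-[(1R,2S)-1-hydroxy-2-methylbutyl]-6-methylidene-9-oxonon-3-enoic acid (CNP0221901.1) | C=C(C/C=C/[C@@H](C(=O)O)[C@H](O)[C@@H](C)CC)CCC(=O)C1=C(O)C[C@@H](C)OC1=O | target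

**Step count and risks**
Total step count: 13. Longest linear sequence: 8 steps (steps 6 to 13, from (2S)-2-methylbutanoic acid); the ring branch (steps 1 to 5) joins at step 12.

Most likely to fail:

1. Step 3. The ester of the nitrile oxide may compete with the tartrate for zinc and erode facial selectivity, and the dipole may dimerise to the furoxan before it adds. The fallback keeps the [3+2] event but sets the stereocentre afterwards with an enzyme. It sets out from compound 3: dehydrochlorination with Et3N in the presence of propyne should give the aromatic cycloadduct methyl 2-(5-methyl-1,2-oxazol-3-yl)acetate F1. N–O cleavage with Mo(CO)6 in wet MeCN should give the enaminone methyl (3Z)-3-amino-5-oxohex-3-enoate F2, and cold dilute aqueous HCl should hydrolyse it to methyl 3,5-dioxohexanoate F3. A regioselective, (R)-selective alcohol dehydrogenase (ketoreductase, NADP+, i-PrOH for cofactor recycling, pH 7 buffer) should then reduce only the C5 ketone. The fallback comes back to the route at compound 8, which is lactonised to 9 as in the second stage of step 5.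

2. Step 5. The single reductive operation may stop short of complete C–S hydrogenolysis, or may over-reduce the β-keto ester on the nickel surface. The fallback separates the two tasks and avoids sulfur. It sets out from compound 6: TsCl in pyridine should give methyl 2-[(5S)-5-{[(4-methylbenzenesulfonyl)oxy]methyl}-4,5-dihydro-1,2-oxazol-3-yl]acetate F4. Hydride displacement with NaBH4 in DMSO at 60 °C should give methyl 2-[(5R)-5-methyl-4,5-dihydro-1,2-oxazol-3-yl]acetate F5. N–O cleavage with Mo(CO)6 in MeCN/H2O at 80 °C should then give the hydroxy keto ester, so the fallback comes back at compound 8, again lactonised to 9 with NaOH and then HCl.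

3. Step 10. The coupling may give too much of the linear regioisomer, or the catalyst may stall on the hindered, oxygen-rich alkene. The fallback makes the same C–C bond by allyl–alkenyl cross-coupling. It sets out from compounds 17 and 18. Allylic C–H acetoxylation of 17 (Pd(OAc)2, benzoquinone, DMSO/AcOH, 40 °C) should give the linear allylic acetate tert-butyl (2R,3E)-5-(acetyloxy)-2-[(1R,2S)-2-methyl-1-[(triethylsilyl)oxy]butyl]pent-3-enoate F6. Hydrostannation of 18 at the internal carbon (Bu3SnH, Mo(CO)3(CNtBu)3, THF, 55 °C) should give methyl 4-(tributylstannyl)pent-4-enoate F7. Stille coupling of F6 with F7 (Pd2(dba)3, LiCl, DMF, 40 °C) at the unhindered allyl terminus should keep the (E) geometry, and the fallback comes back at compound 19.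

Further compounds
F1 | step 3 | methyl 2-(5-methyl-1,2-oxazol-3-yl)acetate | COC(=O)Cc1cc(C)on1
F2 | step 3 | methyl (3Z)-3-amino-5-oxohex-3-enoate | COC(=O)C/C(N)=C/C(C)=O
F3 | step 3 | methyl 3,5-dioxohexanoate | COC(=O)CC(=O)CC(C)=O
F4 | step 5 | methyl 2-[(5S)-5-{[(4-methylbenzenesulfonyl)oxy]methyl}-4,5-dihydro-1,2-oxazol-3-yl]acetate | C1[C@@H](COS(=O)(=O)c2ccc(C)cc2)ON=C1CC(=O)OC
F5 | step 5 | methyl 2-[(5R)-5-methyl-4,5-dihydro-1,2-oxazol-3-yl]acetate | C1[C@@H](C)ON=C1CC(=O)OC
F6 | step 10 | tert-butyl (2R,3E)-5-(acetyloxy)-2-[(1R,2S)-2-methyl-1-[(triethylsilyl)oxy]butyl]pent-3-enoate | CC(=O)OC/C=C/[C@@H](C(=O)OC(C)(C)C)[C@H](O[Si](CC)(CC)CC)[C@@H](C)CC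
F7 | step 10 | methyl 4-(tributylstannyl)pent-4-enoate | C=C(CCC(=O)OC)[Sn](CCCC)(CCCC)CCCC
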